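**Retrosynthetic overview**

1. The target comes from its C5 epimer by base equilibration; the C5 epimer comes from one open-chain precursor, an α-ethoxyvinyl chloride tethered to an (E)-trisubstituted styrene, by a palladium cascade that forms C7a–C3a and then C2–C3.
2. Ring order: carbocycle first (6-exo carbopalladation), dihydrofuran second (C(sp3)–H alkylation), both in the same operation; no ring exists before it.
3. Enabling feature: in the dihydrofuran ring O1–C2–C3–C3a–C7a, C2 is an O-bound CH–CH3 (the methylene of an ethyl enol ether), C3a is quaternary, and C7a=C7–C6=O is a vinylogous ester. The precursor therefore needs only an OEt group on C7a, and palladium delivered to C3 has no β-hydrogen and sits 1,5 to the O–CH2 hydrogens.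
4. The precursor comes from ethoxyacetylene and a Weinreb amide (then HCl); the amide from an auxiliary-controlled glycolate alkylation with an (E)-allylic bromide; the bromide from an HWE ester of 3,4,5-trimethoxybenzaldehyde.
5. Stereocontrol: alkene geometry sets C3/C3a; C5 (from the auxiliary) selects the alkene face; the palladacycle sets C2; C5 is finally moved to its more stable configuration.

Key step: step 10

Remark: atom numbers (O1, C2, C3, C3a, C4–C7, C7a) are the benzofuran numbers of the target and are used for the corresponding atoms of all precursors.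

Assumption: the facial sense of the carbopalladation is the one argued in step 10 (methoxy ends up cis to allyl). If the opposite face reacted, the mirror-image auxiliary series would be used and step 11 omitted.

**Route**

Step 1
Reactants: 1 triethyl phosphonoacetate; 2 allyl bromide
Product: 3 ethyl 2-(diethoxyphosphoryl)pent-4-enoate (racemic)
Conditions: NaH, THF, 0 °C → rt (1 in slight excess)
Reagents that add atoms: none
Why: SN2 C-alkylation of the stabilised phosphonoacetate carbanion; the excess of 1 limits dialkylation, and the stereocentre of 3 is destroyed in step 2.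

Step 2
Reactants: 3 ethyl 2-(diethoxyphosphoryl)pent-4-enoate; 4 3,4,5-trimethoxybenzaldehyde
Product: 5 ethyl (2E)-2-(prop-2-en-1-yl)-3-(3,4,5-trimethoxyphenyl)prop-2-enoate
Conditions: NaH, THF, 0 °C → rt
Reagents that add atoms: none
Why: Horner–Wadsworth–Emmons olefination; with an α-substituted phosphonoacetate and an aryl aldehyde the reversible addition should funnel to the (E)-ester (aryl trans to CO2Et, hence cis to allyl), the geometry that later fixes the C3/C3a relationship.

Step 3
Reactants: 5 ethyl (2E)-2-(prop-2-en-1-yl)-3-(3,4,5-trimethoxyphenyl)prop-2-enoate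
Product: 6 (2E)-2-(prop-2-en-1-yl)-3-(3,4,5-trimethoxyphenyl)prop-2-en-1-ol
Conditions: i-Bu2AlH (2.3 equiv), CH2Cl2, −78 → 0 °C; aqueous potassium sodium tartrate work-up
Reagents that add atoms: none
Why: 1,2-reduction of the conjugated ester to the allylic alcohol, which leaves both C=C bonds and the alkene geometry untouched.

Step 4
Reactants: 6 (2E)-2-(prop-2-en-1-yl)-3-(3,4,5-trimethoxyphenyl)prop-2-en-1-ol
Product: 7 5-[(1E)-2-(bromomethyl)penta-1,4-dien-1-yl]-1,2,3-trimethoxybenzene
Conditions: CBr4, PPh3, CH2Cl2, 0 °C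
Reagents that add atoms: carbon tetrabromide, BrC(Br)(Br)Br
Why: Appel bromination (SN2 on the alkoxyphosphonium salt) under neutral conditions should give the primary allylic bromide without allylic transposition or E/Z isomerisation.

Step 5
Reactants: 8 (R)-4-benzyl-1,3-oxazolidin-2-one; 9 methoxyacetyl chloride
Product: 10 (4R)-4-benzyl-3-(methoxyacetyl)-1,3-oxazolidin-2-one
Conditions: n-BuLi, THF, −78 °C; then 9, −78 → 0 °C
Reagents that add atoms: none
Why: N-acylation of the lithiated oxazolidinone with an acid chloride, the standard preparation of an Evans-type glycolate imide.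

Step 6
Reactants: 10 (4R)-4-benzyl-3-(methoxyacetyl)-1,3-oxazolidin-2-one; 7 5-[(1E)-2-(bromomethyl)penta-1,4-dien-1-yl]-1,2,3-trimethoxybenzene
Product: 11 (4R)-4-benzyl-3-[(2S,4E)-2-methoxy-4-(prop-2-en-1-yl)-5-(3,4,5-trimethoxyphenyl)pent-4-enoyl]-1,3-oxazolidin-2-one
Conditions: NaN(SiMe3)2, THF, −78 °C; then 7, −78 → −45 °C
Reagents that add atoms: none
Why: Evans-type asymmetric glycolate alkylation; the chelated (Z)-sodium enolate is alkylated by the reactive allylic bromide on the face opposite the benzyl group of the (R)-auxiliary, which sets C5 as (S).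

Step 7
Reactants: 11 (4R)-4-benzyl-3-[(2S,4E)-2-methoxy-4-(prop-2-en-1-yl)-5-(3,4,5-trimethoxyphenyl)pent-4-enoyl]-1,3-oxazolidin-2-one
Product: 12 (2S,4E)-N,2-dimethoxy-N-methyl-4-(prop-2-en-1-yl)-5-(3,4,5-trimethoxyphenyl)pent-4-enamide
Conditions: MeNH(OMe)·HCl, AlMe3, CH2Cl2, 0 °C → rt
Reagents that add atoms: N,O-dimethylhydroxylamine hydrochloride, CNOC.Cl
Why: aluminium amide transamination of the N-acyloxazolidinone (Weinreb amide formation), assisted by the α-methoxy group; C5 is not touched and the auxiliary is released.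

Step 8
Reactants: 12 (2S,4E)-N,2-dimethoxy-N-methyl-4-(prop-2-en-1-yl)-5-(3,4,5-trimethoxyphenyl)pent-4-enamide; 13 ethoxyacetylene
Product: 14 (4S,6E)-1-ethoxy-4-methoxy-6-(prop-2-en-1-yl)-7-(3,4,5-trimethoxyphenyl)hept-6-en-1-yn-3-one
Conditions: 13, n-BuLi, THF, −78 °C; then 12, −78 → −30 °C; cold pH 7 buffer; used at once
Reagents that add atoms: none
Why: acylation of lithium ethoxyacetylide by the Weinreb amide; the stable chelated tetrahedral adduct should prevent over-addition and α-epimerisation, and the neutral work-up releases the alkoxy ynone.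

Step 9
Reactants: 14 (4S,6E)-1-ethoxy-4-methoxy-6-(prop-2-en-1-yl)-7-(3,4,5-trimethoxyphenyl)hept-6-en-1-yn-3-one
Product: 15 (1Z,4S,6E)-1-chloro-1-ethoxy-4-methoxy-6-(prop-2-en-1-yl)-7-(3,4,5-trimethoxyphenyl)hepta-1,6-dien-3-one
Conditions: HCl (1.0 M in Et2O, 1.05 equiv), CH2Cl2, −78 °C; volatiles removed cold; used crude under argon
Reagents that add atoms: hydrogen chloride, Cl
Why: hydrochlorination of an alkoxyalkyne; protonation at C7 (β to oxygen, α to the ketone) gives a ketene-oxonium ion that chloride captures at C7a, and anti addition places chlorine cis to the acyl group.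

Step 10
Reactants: 15 (1Z,4S,6E)-1-chloro-1-ethoxy-4-methoxy-6-(prop-2-en-1-yl)-7-(3,4,5-trimethoxyphenyl)hepta-1,6-dien-3-one
Product: 19 (2S,3R,3aR,5S)-5-methoxy-2-methyl-3a-(prop-2-en-1-yl)-3-(3,4,5-trimethoxyphenyl)-3,3a,4,5-tetrahydro-1-benzofuran-6(2H)-one, via alkenylpalladium chloride 16 (not isolated), via benzylic alkylpalladium chloride 17 (not isolated), via oxapalladacycle 18 (not isolated)
Conditions: Pd(PCy3)2 (10 mol %), CsO2CCMe3 (2.2 equiv), 4 Å molecular sieves, toluene, 60 °C then 105 °C
Reagents that add atoms: none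
Why: Proposed new method: zerovalent palladium inserts into the activated C–Cl bond of the vinylogous chloroformate with retention (16), the alkenylpalladium adds syn across the tethered (E)-styrene in a 6-exo-trig carbopalladation that forms C7a–C3a and the carbocycle (17), and because C3a is quaternary the benzylic palladium at C3 has no β-hydrogen and instead cleaves one O–CH2 hydrogen of the ethoxy group by pivalate-assisted concerted metalation–deprotonation to the six-membered oxapalladacycle 18, whose C(sp3)–C(sp3) reductive elimination forms C2–C3 and closes the dihydrofuran (a five-membered ring made through a six-membered palladacycle). The closest known reactions are domino Heck carbopalladation/C(sp3)–H alkylation cascades of aryl halides that run through neopentyl-type alkylpalladium species and six-membered palladacycles, and palladium-catalysed C–H functionalisation of O-alkyl groups; not yet shown are the alkoxyvinyl chloride, the secondary benzylic palladium centre and an ether methylene as the C–H partner. C3a and C3 are set together by the syn addition to the (E)-alkene and the retentive reductive elimination, which places aryl and allyl cis; the alkene face is chosen by C5, whose methoxy group should avoid the crowded face that carries the palladium-bearing C3 in the eclipsed four-centre transition state, so that the (5S)-chain should deliver (3aR) with methoxy cis to allyl. C2 is set when the oxapalladacycle forms and collapses, the methyl group taking the position away from the C3 aryl group (2,3-trans). The step needs the ether C–H cleavage to outrun protodepalladation, 1,4-palladium migration to C7–H and insertion into the C7a=C7 bond; the absence of any β-hydrogen, the unstrained six-membered palladacycle, the acidifying vinylogous-ester oxygen next to C2 and the poor acceptor quality of the donor-substituted C7a=C7 bond should secure this, and the weak base is chosen to keep C5 of 15 from epimerising before ring closure.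

Step 11
Reactants: 19 (2S,3R,3aR,5S)-5-methoxy-2-methyl-3a-(prop-2-en-1-yl)-3-(3,4,5-trimethoxyphenyl)-3,3a,4,5-tetrahydro-1-benzofuran-6(2H)-one
Product: 20 (2S,3R,3aR,5R)-5-methoxy-2-methyl-3a-(prop-2-en-1-yl)-3-(3,4,5-trimethoxyphenyl)-3,3a,4,5-tetrahydro-1-benzofuran-6(2H)-one
Conditions: KOt-Bu (0.2 equiv), t-BuOH/THF, 0 °C → rt; residual 19 recycled
Reagents that add atoms: none
Why: thermodynamic epimerisation at C5 through the ketone enolate; in 20 the methoxy group is pseudo-equatorial and trans to the pseudo-axial 3a-allyl group, whereas 19 carries a 1,3-diaxial methoxy/allyl interaction, and C2, C3 and C3a have no acidic hydrogen.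

**Compound list**

1 | triethyl phosphonoacetate | CCOC(=O)CP(=O)(OCC)OCC | starting material
2 | allyl bromide | C=CCBr | starting material
3 | ethyl 2-(diethoxyphosphoryl)pent-4-enoate (racemic) | CCOC(=O)C(CC=C)P(=O)(OCC)OCC | intermediate
4 | 3,4,5-trimethoxybenzaldehyde | COc1cc(C=O)cc(OC)c1OC | starting material
5 | ethyl (2E)-2-(prop-2-en-1-yl)-3-(3,4,5-trimethoxyphenyl)prop-2-enoate | CCOC(=O)/C(CC=C)=C/c1cc(OC)c(OC)c(OC)c1 | intermediate
6 | (2E)-2-(prop-2-en-1-yl)-3-(3,4,5-trimethoxyphenyl)prop-2-en-1-ol | OC/C(CC=C)=C/c1cc(OC)c(OC)c(OC)c1 | intermediate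
7 | 5-[(1E)-2-(bromomethyl)penta-1,4-dien-1-yl]-1,2,3-trimethoxybenzene | BrC/C(CC=C)=C/c1cc(OC)c(OC)c(OC)c1 | intermediate
8 | (R)-4-benzyl-1,3-oxazolidin-2-one | O=C1N[C@H](Cc2ccccc2)CO1 | starting material
9 | methoxyacetyl chloride | COCC(Cl)=O | starting material
10 | (4R)-4-benzyl-3-(methoxyacetyl)-1,3-oxazolidin-2-one | COCC(=O)N1[C@H](Cc2ccccc2)COC1=O | intermediate
11 | (4R)-4-benzyl-3-[(2S,4E)-2-methoxy-4-(prop-2-en-1-yl)-5-(3,4,5-trimethoxyphenyl)pent-4-enoyl]-1,3-oxazolidin-2-one | CO[C@@H](C/C(CC=C)=C/c1cc(OC)c(OC)c(OC)c1)C(=O)N1[C@H](Cc2ccccc2)COC1=O | intermediate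
12 | (2S,4E)-N,2-dimethoxy-N-methyl-4-(prop-2-en-1-yl)-5-(3,4,5-trimethoxyphenyl)pent-4-enamide | CO[C@@H](C/C(CC=C)=C/c1cc(OC)c(OC)c(OC)c1)C(=O)N(C)OC | intermediate
13 | ethoxyacetylene | CCOC#C | starting material
14 | (4S,6E)-1-ethoxy-4-methoxy-6-(prop-2-en-1-yl)-7-(3,4,5-trimethoxyphenyl)hept-6-en-1-yn-3-one | CCOC#CC(=O)[C@@H](OC)C/C(CC=C)=C/c1cc(OC)c(OC)c(OC)c1 | intermediate
15 | (1Z,4S,6E)-1-chloro-1-ethoxy-4-methoxy-6-(prop-2-en-1-yl)-7-(3,4,5-trimethoxyphenyl)hepta-1,6-dien-3-one | CCO/C(Cl)=C/C(=O)[C@@H](OC)C/C(CC=C)=C/c1cc(OC)c(OC)c(OC)c1 | intermediate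
16 | alkenylpalladium chloride from oxidative addition: divalent palladium in place of the chlorine of 15, geometry retained (phosphine ligand not drawn) | CCO/C([Pd]Cl)=C/C(=O)[C@@H](OC)C/C(CC=C)=C/c1cc(OC)c(OC)c(OC)c1 | intermediate
17 | benzylic alkylpalladium chloride from 6-exo carbopalladation: cyclohexenone ring closed, palladium on C3, C3a/C3/C5 configured as in 19 (phosphine ligand not drawn) | C=CC[C@@]1(C[C@H](OC)C(=O)C=C1OCC)[C@H]([Pd]Cl)c1cc(OC)c(OC)c(OC)c1 | intermediate
18 | six-membered oxapalladacycle: palladium bridging C2 and C3 of 19 (phosphine ligand not drawn) | C=CC[C@]12C[C@H](OC)C(=O)C=C1O[C@@H](C)[Pd][C@@H]2c1cc(OC)c(OC)c(OC)c1 | intermediate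
19 | (2S,3R,3aR,5S)-5-methoxy-2-methyl-3a-(prop-2-en-1-yl)-3-(3,4,5-trimethoxyphenyl)-3,3a,4,5-tetrahydro-1-benzofuran-6(2H)-one | C=CC[C@]12C[C@H](OC)C(=O)C=C1O[C@@H](C)[C@@H]2c1cc(OC)c(OC)c(OC)c1 | intermediate
20 | (2S,3R,3aR,5R)-5-methoxy-2-methyl-3a-(prop-2-en-1-yl)-3-(3,4,5-trimethoxyphenyl)-3,3a,4,5-tetrahydro-1-benzofuran-6(2H)-one | C=CC[C@]12C[C@@H](OC)C(=O)C=C1O[C@@H](C)[C@@H]2c1cc(OC)c(OC)c(OC)c1 | target

**Summary**

Total step count: 11. Longest linear sequence: 10 steps (steps 1–4 and 6–11, from triethyl phosphonoacetate).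

**Steps most likely to fail**

1. Step 10 (Proposed new method). The benzylic alkylpalladium intermediate may be diverted before it reaches the ether C–H bond (protodepalladation, 1,4-migration of palladium, insertion into the C7a=C7 bond), or the C–H cleavage may give the wrong C2 configuration. The fallback uses known chemistry, sets out from 15 and comes back at 19. Cyclisation–anion capture with Pd(PPh3)4 (5 mol %) and tributyl(1-ethoxyvinyl)stannane in toluene at 90 °C, that is the same 6-exo Heck carbopalladation followed by Stille coupling of the alkylpalladium species, should give the doubly O-ethylated enol ether F1. Brief treatment with oxalic acid on wet silica should unmask the methyl ketone F2 without touching the vinylogous ester. NaBH4 in MeOH at −40 °C should reduce only the methyl ketone, with Felkin–Anh control by C3 (quaternary C3a as the large group) leading to the (2S)-alcohol F3. Pyridinium p-toluenesulfonate in benzene at 60 °C should then close the dihydrofuran by intramolecular addition–elimination at C7a with loss of ethanol, giving 19.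

2. Step 9. The ketene-oxonium ion formed on protonation may be dealkylated by chloride (loss of chloroethane to an acylketene), or the acid may hydrate the ynol ether; either process destroys the enol-ether oxygen that step 10 needs. The fallback sets out from 12 and comes back at 19. HC≡CMgBr in THF at 0 °C should give the terminal ynone F4. N-Bromosuccinimide with AgNO3 (10 mol %) in acetone should give the bromoalkynone F5. Conjugate addition of ethanol (1.1 equiv, DABCO 10 mol %, CH2Cl2, 0 °C) should give the bromo enol ether F6, the bromide analogue of 15, which would be carried through the conditions of step 10 to 19.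

3. Step 8. The alkoxy ynone is a strong Michael acceptor and hydrates easily, so loss during the basic aqueous work-up, over-addition or partial epimerisation at C5 is possible. The fallback sets out from 12 and comes back at 14. i-Bu2AlH in THF at −78 °C should stop at the aldehyde F7, which is used at once. Lithium ethoxyacetylide in THF at −78 °C should add to give the propargylic alcohol F8 (both carbinol epimers, of no consequence). MnO2 in CH2Cl2 should oxidise it under neutral, anhydrous conditions to 14.

**Further compounds**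

F1 | step 10 | (4R,6S)-3-ethoxy-4-[(1R)-2-ethoxy-1-(3,4,5-trimethoxyphenyl)prop-2-en-1-yl]-6-methoxy-4-(prop-2-en-1-yl)cyclohex-2-en-1-one | C=CC[C@@]1(C[C@H](OC)C(=O)C=C1OCC)[C@H](C(=C)OCC)c1cc(OC)c(OC)c(OC)c1
F2 | step 10 | (4R,6S)-3-ethoxy-6-methoxy-4-[(1R)-2-oxo-1-(3,4,5-trimethoxyphenyl)propyl]-4-(prop-2-en-1-yl)cyclohex-2-en-1-one | C=CC[C@@]1(C[C@H](OC)C(=O)C=C1OCC)[C@H](C(C)=O)c1cc(OC)c(OC)c(OC)c1
F3 | step 10 | (4R,6S)-3-ethoxy-4-[(1R,2S)-2-hydroxy-1-(3,4,5-trimethoxyphenyl)propyl]-6-methoxy-4-(prop-2-en-1-yl)cyclohex-2-en-1-one | C=CC[C@@]1(C[C@H](OC)C(=O)C=C1OCC)[C@H]([C@H](C)O)c1cc(OC)c(OC)c(OC)c1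
F4 | step 9 | (4S,6E)-4-methoxy-6-(prop-2-en-1-yl)-7-(3,4,5-trimethoxyphenyl)hept-6-en-1-yn-3-one | C#CC(=O)[C@@H](OC)C/C(CC=C)=C/c1cc(OC)c(OC)c(OC)c1
F5 | step 9 | (4S,6E)-1-bromo-4-methoxy-6-(prop-2-en-1-yl)-7-(3,4,5-trimethoxyphenyl)hept-6-en-1-yn-3-one | BrC#CC(=O)[C@@H](OC)C/C(CC=C)=C/c1cc(OC)c(OC)c(OC)c1
F6 | step 9 | (1Z,4S,6E)-1-bromo-1-ethoxy-4-methoxy-6-(prop-2-en-1-yl)-7-(3,4,5-trimethoxyphenyl)hepta-1,6-dien-3-one | CCO/C(Br)=C/C(=O)[C@@H](OC)C/C(CC=C)=C/c1cc(OC)c(OC)c(OC)c1
F7 | step 8 | (2S,4E)-2-methoxy-4-(prop-2-en-1-yl)-5-(3,4,5-trimethoxyphenyl)pent-4-enal | O=C[C@@H](OC)C/C(CC=C)=C/c1cc(OC)c(OC)c(OC)c1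
F8 | step 8 | (4S,6E)-1-ethoxy-4-methoxy-6-(prop-2-en-1-yl)-7-(3,4,5-trimethoxyphenyl)hept-6-en-1-yn-3-ol (both C3 epimers) | CCOC#CC(O)[C@@H](OC)C/C(CC=C)=C/c1cc(OC)c(OC)c(OC)c1
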